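## Retrosynthetic overview

1. Only one ring is built, and it is built last. The dihydropyran ring (O1–C8a bond) closes by visible-light ipso-substitution of an aryl OMe by the tertiary hydroxyl of a seco-chroman. The benzene ring is bought.
2. C4–C4a comes from hydroboration/Suzuki coupling of the single vinyl group of a C45 bis-carbinol polyene with a bromoarene.
3. The C45 chain is three C15 units. The farnesyl-head/nerolidol-tail CH2–CH2 bond comes from allylic sulfone alkylation and desulfonylation. The farnesyl-tail/nerolidol-vinyl bond comes from an allyl–alkenyl Suzuki coupling.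
4. Both stereocentres are C3 of (3S,6E)-nerolidol, which is used twice. Neither C–O bond at these centres is ever broken.

Assumption: the SMILES is read as 2S at the chroman and S at the side-chain carbinol, and natural (+)-(3S,6E)-nerolidol and 4-methoxy-2,3-dimethylphenol are taken as catalogue compounds.

## Route

Step 1
Reactants: 1 (2E,6E)-farnesyl bromide
Product: 2 (2E,6E)-farnesyl phenyl sulfone
Conditions: PhSO2Na (1.3 equiv), DMF, 0 °C to rt
Reagents that add atoms: sodium benzenesulfinate, [Na+].[O-]S(=O)c1ccccc1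
Why: SN2 S-alkylation of the sulfinate at the primary allylic bromide proceeds without allylic shift, so both E-alkenes are kept and no stereocentre is made.

Step 2
Reactants: 2 (2E,6E)-farnesyl phenyl sulfone
Product: 3 (2E,6E,10E)-2,6,10-trimethyl-12-(phenylsulfonyl)dodeca-2,6,10-trien-1-ol
Conditions: SeO2 (0.1 equiv), t-BuOOH (3 equiv), salicylic acid (0.1 equiv), CH2Cl2, 0 °C to rt
Reagents that add atoms: tert-butyl hydroperoxide, CC(C)(C)OO
Why: Riley-type SeO2 allylic oxidation (ene reaction then [2,3]-shift, catalytic variant) attacks the least hindered, most electron-rich terminal isopropylidene, the 2,3-alkene being deactivated by the sulfone, and gives the E-configured primary allylic alcohol.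

Step 3
Reactants: 3 (2E,6E,10E)-2,6,10-trimethyl-12-(phenylsulfonyl)dodeca-2,6,10-trien-1-ol
Product: 4 (2E,6E,10E)-12-bromo-3,7,11-trimethyldodeca-2,6,10-trienyl phenyl sulfone
Conditions: CBr4 (1.2 equiv), PPh3 (1.25 equiv), CH2Cl2, −20 to 0 °C
Reagents that add atoms: carbon tetrabromide, BrC(Br)(Br)Br
Why: The Appel reaction converts the primary allylic alcohol into the bromide by SN2 displacement of the oxyphosphonium ion under neutral conditions that leave alkene geometry and the sulfone untouched.

Step 4
Reactants: 5 (3S,6E)-nerolidol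
Product: 7 (3S,1E,6E)-1-(pinacolatoboryl)nerolidol, via bis(catecholboryl) adduct 6 (not isolated)
Conditions: catBCl (2.5 equiv), Pd2(dba)3 (2.5 mol %), (3,5-tBu2C6H3)2P(tBu) (6 mol %), Cy2NMe (5 equiv), PhCF3, 70 °C; then pinacol (4 equiv), rt; aq NaHCO3
Reagents that add atoms: B-chlorocatecholborane, ClB1Oc2ccccc2O1; pinacol, CC(C)(O)C(C)(C)O
Why: In this boryl-Heck reaction zerovalent palladium inserts into the B–Cl bond, the boryl-palladium species adds only across the unhindered monosubstituted alkene with boron at the terminus, and β-hydride elimination, possible only at the boron-bearing carbon because C3 is quaternary, gives the E-alkenyl boronate while the transiently O-borylated C3 stereocentre is untouched.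

Step 5
Reactants: 4 (2E,6E,10E)-12-bromo-3,7,11-trimethyldodeca-2,6,10-trienyl phenyl sulfone; 7 (3S,1E,6E)-1-(pinacolatoboryl)nerolidol
Product: 8 (2E,6E,10E,13E,15S,18E)-15-hydroxy-3,7,11,15,19,23-hexamethyltetracosa-2,6,10,13,18,22-hexaenyl phenyl sulfone
Conditions: Pd(PPh3)4 (5 mol %), K3PO4 (3 equiv), THF/H2O 10:1, 40 °C
Reagents that add atoms: none
Why: The Suzuki–Miyaura allyl–alkenyl coupling through a π-allylpalladium intermediate forms the bond at the less hindered CH2 terminus with retention of both alkene geometries, the primary allylic sulfone ionising far more slowly than the bromide and the carbinol stereocentre being a spectator.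

Step 6
Reactants: 5 (3S,6E)-nerolidol
Product: 9 (2E,6E,10S)-2,6,10-trimethyldodeca-2,6,11-triene-1,10-diol
Conditions: SeO2 (0.1 equiv), t-BuOOH (2.5 equiv), salicylic acid (0.1 equiv), CH2Cl2, 0 °C
Reagents that add atoms: tert-butyl hydroperoxide, CC(C)(C)OO
Why: Riley-type SeO2 allylic oxidation prefers the E-methyl of the terminal isopropylidene over the internal trisubstituted alkene and ignores the vinyl group, which has no allylic hydrogen, so the S carbinol is carried through unchanged.

Step 7
Reactants: 9 (2E,6E,10S)-2,6,10-trimethyldodeca-2,6,11-triene-1,10-diol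
Product: 10 (3S,6E,10E)-12-bromo-3,7,11-trimethyldodeca-1,6,10-trien-3-ol
Conditions: CBr4 (1.1 equiv), PPh3 (1.15 equiv), CH2Cl2, −30 to 0 °C, used at once
Reagents that add atoms: carbon tetrabromide, BrC(Br)(Br)Br
Why: The Appel reaction is selective for the primary allylic hydroxyl because the tertiary carbinol cannot form or displace an oxyphosphonium ion at this temperature, so the stereocentre and both alkene geometries survive.

Step 8
Reactants: 8 (2E,6E,10E,13E,15S,18E)-15-hydroxy-3,7,11,15,19,23-hexamethyltetracosa-2,6,10,13,18,22-hexaenyl phenyl sulfone; 10 (3S,6E,10E)-12-bromo-3,7,11-trimethyldodeca-1,6,10-trien-3-ol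
Product: 12 (3S,6E,10E,14E,18E,22E,25E,27S,30E)-3,7,11,15,19,23,27,31,35-nonamethylhexatriaconta-1,6,10,14,18,22,25,30,34-nonaene-3,27-diol, via alkylated C45 sulfone 11 (not isolated)
Conditions: n-BuLi (2.1 equiv), THF, −78 °C; 10 (1.05 equiv), −78 to −20 °C; then PdCl2(dppp) (5 mol %), LiBHEt3 (5 equiv), 0 °C
Reagents that add atoms: none
Why: Biellmann–Julia-type α-alkylation of the lithiated allylic sulfone with the primary allylic bromide (SN2) is followed by palladium-catalysed hydride desulfonylation, in which hydride goes to the secondary terminus of the π-allyl complex so the E-trisubstituted alkene stays in place, the two carbinols being inert lithium alkoxides and the transient sulfone-bearing stereocentre being erased.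

Step 9
Reactants: 13 4-methoxy-2,3-dimethylphenol
Product: 14 (4-methoxy-2,3-dimethylphenoxy)triisopropylsilane
Conditions: TIPSCl (1.1 equiv), imidazole (2.5 equiv), DMF, rt
Reagents that add atoms: chlorotriisopropylsilane, CC(C)[Si](Cl)(C(C)C)C(C)C
Why: Imidazole-promoted O-silylation of the phenol installs a base-stable, fluoride-labile group that stays a good para electron donor for the later ring closure.

Step 10
Reactants: 14 (4-methoxy-2,3-dimethylphenoxy)triisopropylsilane
Product: 15 (5-bromo-4-methoxy-2,3-dimethylphenoxy)triisopropylsilane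
Conditions: NBS (1.05 equiv), MeCN, 0 °C to rt, dark
Reagents that add atoms: N-bromosuccinimide, O=C1CCC(=O)N1Br
Why: Electrophilic aromatic bromination goes ortho to OMe and para to the C2 methyl because the only other free position is shielded by the bulky silyloxy group.

Step 11
Reactants: 12 (3S,6E,10E,14E,18E,22E,25E,27S,30E)-3,7,11,15,19,23,27,31,35-nonamethylhexatriaconta-1,6,10,14,18,22,25,30,34-nonaene-3,27-diol; 15 (5-bromo-4-methoxy-2,3-dimethylphenoxy)triisopropylsilane
Product: 17 seco-chroman (12 with its vinyl group turned into CH2CH2 bonded to C5 of the 4-methoxy-2,3-dimethyl-1-triisopropylsilyloxybenzene ring; both carbinols S), via B-alkyl-9-BBN borane 16 (not isolated)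
Conditions: 9-BBN-H (1.5 equiv), THF, 0 °C to rt; then 15 (1.2 equiv), Pd(OAc)2 (5 mol %), SPhos (10 mol %), K3PO4 (3 equiv, 3 M aq), THF, 50 °C
Reagents that add atoms: 9-borabicyclo[3.3.1]nonane, B1C2CCCC1CCC2 (its boron framework sits only in 16)
Why: 9-BBN hydroborates the lone monosubstituted alkene anti-Markovnikov far faster than the hindered E-disubstituted and the trisubstituted alkenes, and the B-alkyl Suzuki–Miyaura coupling then forms the C4–C4a bond without touching either carbinol centre.

Step 12
Reactants: 17 seco-chroman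
Product: 19 target (2S)-chromanol CNP0323443.2, via chroman triisopropylsilyl ether 18 (not isolated)
Conditions: [Ir(dF(CF3)ppy)2(5,5'-d(CF3)bpy)]PF6 (2 mol %), 4 Å molecular sieves, ClCH2CH2Cl (0.02 M), 450 nm LEDs, 25 °C, Ar, no base; then Bu4NF (1.5 equiv), AcOH (1.5 equiv), THF, 0 °C to rt
Reagents that add atoms: none
Why: Proposed new method: this is an intramolecular cation-radical-accelerated SNAr in which the excited photocatalyst (about +1.7 V vs SCE) oxidises only the silyloxy-anisole ring (estimated +1.4 V, the alkenes lying near +1.9 V), the tethered tertiary hydroxyl adds through a six-membered transition state to C8a, which is para to the planar silyloxy donor and carries the twisted OMe, proton shift to that OMe and loss of MeOH (taken up by the sieves) give the better stabilised chroman radical cation that the reduced photocatalyst returns to neutral 18, so the cycle is redox- and proton-neutral, attack at C5–H is unproductive without an oxidant, leaving out base keeps O–H PCET and β-scission closed, the C2–O bond is never broken so the S centre is kept with retention, the closest known reaction types are photoredox cation-radical-accelerated SNAr of alkoxyarenes by azoles or amines and anodic ipso-alkoxylation to quinone ketals, and buffered fluoride then frees the phenol.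

## Compound list

1 | (2E,6E)-farnesyl bromide | CC(C)=CCC/C(C)=C/CC/C(C)=C/CBr | starting material
2 | (2E,6E)-farnesyl phenyl sulfone | CC(C)=CCC/C(C)=C/CC/C(C)=C/CS(=O)(=O)c1ccccc1 | intermediate
3 | (2E,6E,10E)-2,6,10-trimethyl-12-(phenylsulfonyl)dodeca-2,6,10-trien-1-ol | OC/C(C)=C/CC/C(C)=C/CC/C(C)=C/CS(=O)(=O)c1ccccc1 | intermediate
4 | (2E,6E,10E)-12-bromo-3,7,11-trimethyldodeca-2,6,10-trienyl phenyl sulfone | BrC/C(C)=C/CC/C(C)=C/CC/C(C)=C/CS(=O)(=O)c1ccccc1 | intermediate
5 | (3S,6E)-nerolidol | CC(C)=CCC/C(C)=C/CC[C@](C)(O)C=C | starting material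
6 | (3S,1E,6E)-nerolidol bearing catecholboryl groups on O3 and C1 (not isolated) | CC(C)=CCC/C(C)=C/CC[C@](C)(OB1Oc2ccccc2O1)/C=C/B1Oc2ccccc2O1 | intermediate
7 | (3S,1E,6E)-3,7,11-trimethyl-1-(4,4,5,5-tetramethyl-1,3,2-dioxaborolan-2-yl)dodeca-1,6,10-trien-3-ol | CC(C)=CCC/C(C)=C/CC[C@](C)(O)/C=C/B1OC(C)(C)C(C)(C)O1 | intermediate
8 | (2E,6E,10E,13E,15S,18E)-15-hydroxy-3,7,11,15,19,23-hexamethyltetracosa-2,6,10,13,18,22-hexaenyl phenyl sulfone | CC(C)=CCC/C(C)=C/CC[C@](C)(O)/C=C/C/C(C)=C/CC/C(C)=C/CC/C(C)=C/CS(=O)(=O)c1ccccc1 | intermediate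
9 | (2E,6E,10S)-2,6,10-trimethyldodeca-2,6,11-triene-1,10-diol | OC/C(C)=C/CC/C(C)=C/CC[C@](C)(O)C=C | intermediate
10 | (3S,6E,10E)-12-bromo-3,7,11-trimethyldodeca-1,6,10-trien-3-ol | BrC/C(C)=C/CC/C(C)=C/CC[C@](C)(O)C=C | intermediate
11 | C45 diol 12 carrying PhSO2 at C13, epimers at C13 (not isolated) | CC(C)=CCC/C(C)=C/CC[C@](C)(O)/C=C/C/C(C)=C/CC/C(C)=C/CC/C(C)=C/C(C/C(C)=C/CC/C(C)=C/CC[C@](C)(O)C=C)S(=O)(=O)c1ccccc1 | intermediate
12 | (3S,6E,10E,14E,18E,22E,25E,27S,30E)-3,7,11,15,19,23,27,31,35-nonamethylhexatriaconta-1,6,10,14,18,22,25,30,34-nonaene-3,27-diol | CC(C)=CCC/C(C)=C/CC[C@](C)(O)/C=C/C/C(C)=C/CC/C(C)=C/CC/C(C)=C/CC/C(C)=C/CC/C(C)=C/CC[C@](C)(O)C=C | intermediate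
13 | 4-methoxy-2,3-dimethylphenol | COc1ccc(O)c(C)c1C | starting material
14 | (4-methoxy-2,3-dimethylphenoxy)triisopropylsilane | COc1ccc(O[Si](C(C)C)(C(C)C)C(C)C)c(C)c1C | intermediate
15 | (5-bromo-4-methoxy-2,3-dimethylphenoxy)triisopropylsilane | COc1c(Br)cc(O[Si](C(C)C)(C(C)C)C(C)C)c(C)c1C | intermediate
16 | B-alkyl-9-BBN from anti-Markovnikov hydroboration of the vinyl group of 12 (not isolated) | CC(C)=CCC/C(C)=C/CC[C@](C)(O)/C=C/C/C(C)=C/CC/C(C)=C/CC/C(C)=C/CC/C(C)=C/CC/C(C)=C/CC[C@](C)(O)CCB1C2CCCC1CCC2 | intermediate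
17 | seco-chroman: aryl-CH2CH2-C(CH3)(OH) polyene, aryl = 2-methoxy-3,4-dimethyl-5-(triisopropylsilyloxy)phenyl, both carbinols S | CC(C)=CCC/C(C)=C/CC[C@](C)(O)/C=C/C/C(C)=C/CC/C(C)=C/CC/C(C)=C/CC/C(C)=C/CC/C(C)=C/CC[C@](C)(O)CCc1cc(O[Si](C(C)C)(C(C)C)C(C)C)c(C)c(C)c1OC | intermediate
18 | 6-O-triisopropylsilyl ether of the target, 2S (not isolated) | CC(C)=CCC/C(C)=C/CC[C@](C)(O)/C=C/C/C(C)=C/CC/C(C)=C/CC/C(C)=C/CC/C(C)=C/CC/C(C)=C/CC[C@@]1(C)CCc2cc(O[Si](C(C)C)(C(C)C)C(C)C)c(C)c(C)c2O1 | intermediate
19 | (2S)-2-[(3E,7E,11E,15E,19E,22E,24S,27E)-24-hydroxy-4,8,12,16,20,24,28,32-octamethyltritriaconta-3,7,11,15,19,22,27,31-octaenyl]-2,7,8-trimethylchroman-6-ol | CC(C)=CCC/C(C)=C/CC[C@](C)(O)/C=C/C/C(C)=C/CC/C(C)=C/CC/C(C)=C/CC/C(C)=C/CC/C(C)=C/CC[C@@]1(C)CCc2cc(O)c(C)c(C)c2O1 | target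

## Step count

- **Total steps:** 12.
- **Longest linear sequence:** 7 (steps 1, 2, 3, 5, 8, 11, 12).

## Steps most likely to fail

**Step 12 (the new ring closure).**
- **Risks.** A neutral tertiary alcohol may attack the stabilised radical cation too slowly. The more easily oxidised product competes for the excited catalyst. The silyl group may be lost from the radical cation.
- **Fallback.** It sets out from 17 and comes back at 19, using known two-electron chemistry.
  - Bu4NF/AcOH frees the phenol and gives the 4-methoxyphenol seco-chromanol F1.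
  - PhI(OAc)2 with NaHCO3 in MeCN at 0 °C is a standard hypervalent-iodine phenol dearomatisation. The tethered tertiary hydroxyl captures the phenoxenium ion at the para carbon that bears OMe. This gives the 8a-methoxychroman-6(8aH)-one quinone monoketal F2 as C8a epimers, with C2 untouched.
  - Ascorbic acid in aqueous THF, the classical tocopherone-to-tocopherol reduction, expels methanol and re-aromatises to 19.

**Step 4 (boryl-Heck on a free tertiary allylic alcohol).**
- **Risks.** β-Boryloxy elimination or ionisation of the O-borylated carbinol would destroy the stereocentre.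
- **Fallback.** It sets out from 5 and comes back at 7.
  - TESOTf and 2,6-lutidine mask the hydroxyl and give the nerolidol triethylsilyl ether F3.
  - Boron is then introduced without any B–Cl reagent, by ruthenium-hydride borylative coupling with vinyl-Bpin. The conditions are RuHCl(CO)(PCy3)2 in toluene at 80 °C. The alkene inserts into Ru–B, β-hydride elimination follows, and ethylene is lost. This gives the silyl-protected E-alkenyl boronate F4.
  - Bu4NF/AcOH removes silicon and gives 7.

**Step 11 (late hydroboration/Suzuki coupling).**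
- **Risks.** The reaction must be chemoselective on a nonaene with two free hydroxyls. The ortho-substituted aryl bromide is electron-rich and may be slow in oxidative addition.
- **Fallback.** It sets out from 12 and comes back at 17. It forms C4–C4a by radical conjugate addition instead of cross-coupling.
  - Catecholborane (3.3 equiv) with RhCl(PPh3)3 (2 mol %) gives the tris(catecholboryl) compound F5.
  - F5 undergoes air-initiated radical-chain reductive alkylation of 2,3-dimethyl-1,4-benzoquinone, the known organoborane–quinone reaction. After hydrolysis this gives the alkylated hydroquinone F6.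
  - Bulky TIPSCl with imidazole silylates only the less hindered hydroxyl and gives the mono-silylated hydroquinone F7.
  - MeI/K2CO3 in acetone methylates the remaining phenol and gives 17.

## Further compounds

F1 | step 12 | 4-methoxyphenol seco-chromanol (17 without the silyl group) | CC(C)=CCC/C(C)=C/CC[C@](C)(O)/C=C/C/C(C)=C/CC/C(C)=C/CC/C(C)=C/CC/C(C)=C/CC/C(C)=C/CC[C@](C)(O)CCc1cc(O)c(C)c(C)c1OC
F2 | step 12 | (2S)-8a-methoxy-2,7,8-trimethyl-2-(side chain)-chroman-6(8aH)-one quinone monoketal, C8a epimers | CC(C)=CCC/C(C)=C/CC[C@](C)(O)/C=C/C/C(C)=C/CC/C(C)=C/CC/C(C)=C/CC/C(C)=C/CC/C(C)=C/CC[C@@]1(C)CCC2=CC(=O)C(C)=C(C)C2(OC)O1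
F3 | step 4 | (3S,6E)-nerolidol triethylsilyl ether | CC(C)=CCC/C(C)=C/CC[C@](C)(O[Si](CC)(CC)CC)C=C
F4 | step 4 | (3S,1E,6E)-1-(pinacolatoboryl)nerolidol triethylsilyl ether | CC(C)=CCC/C(C)=C/CC[C@](C)(O[Si](CC)(CC)CC)/C=C/B1OC(C)(C)C(C)(C)O1
F5 | step 11 | tris(catecholboryl) compound from 12 (both O-borylated, terminal C-borylated) | CC(C)=CCC/C(C)=C/CC[C@](C)(OB1Oc2ccccc2O1)/C=C/C/C(C)=C/CC/C(C)=C/CC/C(C)=C/CC/C(C)=C/CC/C(C)=C/CC[C@](C)(OB1Oc2ccccc2O1)CCB1Oc2ccccc2O1
F6 | step 11 | 5-alkyl-2,3-dimethylhydroquinone carrying the C45 diol chain | CC(C)=CCC/C(C)=C/CC[C@](C)(O)/C=C/C/C(C)=C/CC/C(C)=C/CC/C(C)=C/CC/C(C)=C/CC/C(C)=C/CC[C@](C)(O)CCc1cc(O)c(C)c(C)c1O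
F7 | step 11 | mono-triisopropylsilyl ether of F6 at the less hindered hydroxyl | CC(C)=CCC/C(C)=C/CC[C@](C)(O)/C=C/C/C(C)=C/CC/C(C)=C/CC/C(C)=C/CC/C(C)=C/CC/C(C)=C/CC[C@](C)(O)CCc1cc(O[Si](C(C)C)(C(C)C)C(C)C)c(C)c(C)c1O
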